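Read at 4.0 h, this flask stands in the tail of its decay, so the late behaviour of the earlier runs has to be known better than their opening.

| flask | starting material | acid | scavenger | protic impurity | remark | time |
|---|---|---|---|---|---|---|
| spring | 0.050 M | 3 mM | 0.080 M | 0.050 M | run made earlier |  |
| autumn | 0.075 M | 3 mM | 0.080 M | 0.050 M | run made earlier |  |
| flask | 0.10 M | 3.00 mM | 0.0800 M | 0.0500 M |  | 4.0 h |

| run | time / h | starting material / % | product / % |
|---|---|---|---|
| spring | 0.833 | 40.1 | 31.5 |
| spring | 1.50 | 21.9 | 42.8 |
| spring | 2.50 | 11.1 | 52.1 |
| spring | 3.00 | 7.0 | 54.5 |
| spring | 4.00 | 2.9 | 57.5 |
| autumn | 0.833 | 40.6 | 30.1 |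
| autumn | 1.50 | 22.5 | 42.4 |
| autumn | 2.50 | 12.2 | 52.5 |
| autumn | 3.00 | 9.1 | 55.6 |
| autumn | 4.00 | 5.1 | 59.5 |

(standard deviation of a reading: 0.5 percentage points)

- acid is the free proton; pH is minus the decimal logarithm of its molar concentration
- percentages count the starting material that a species holds: one idle adduct A counts as two
- product is meant together with its idle adduct A
- weak acid is meant together with its idle adduct B
- steps that have been proposed: starting material + acid -> weak acid + acid + product; weak acid <-> conjugate base + acid; starting material -> weak acid + product; starting material + product <-> idle adduct A; starting material + weak acid <-> idle adduct B; weak acid + scavenger -> scavenged by-product; starting material + protic impurity -> quenched substrate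
- in an amount of product, one idle adduct A counts as one product
- what has gone from starting material into another species counts as reacted, even if it can come back

1. part of the starting material that has reacted at 4.0 h
2. pH of the solution at 4.0 h

Take the inputs by what an error in each would cost you. The autumn run opens at 0.885 /h between its first two readings. From 2.50 h to 4.00 h it decays at 0.581 /h, so its opening is faster. This is the tail pace, the pseudo-first-order constant of free starting material late in a run.

My reckoning starts at 2.50 h, so the opening is already inside its starting value. The charges of spring and autumn step evenly towards this flask's, and extending their readings gives 13.3% free starting material. A miss of 0.5 percentage points there costs 0.21 points at 4.0 h. The spring tail pace, 0.895 /h, would instead move the answer by 2.1 points, so the tail pace matters more. I keep the autumn value, whose charge is nearer this flask's. That leaves 5.56%, hence 94.4% reacted.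

The pH follows [acid] instead: doubling [acid] moves it by 0.301, and the proposed catalytic step returns its acid, so I take the charged 3.00 mM.

The forecast, by its own route, gives 94.5% (91.5% to 98.5%) and pH 2.48 (2.2 to 2.55): “In the flask, the quench adds about 0.45–0.5 to the exponent, leaving about 6% starting material.”

The flask gives 94.7% reacted, at pH 2.52.

    starting material + acid → weak acid + acid + product (k = 112 /M/h)
    weak acid ⇌ conjugate base + acid, settled at all times (K = 3.20 × 10⁻⁷ M)
    starting material → weak acid + product (k = 0.237 /h)
    starting material + product ⇌ idle adduct A, settled at all times (K = 7.21 /M)
    starting material + weak acid ⇌ idle adduct B, settled at all times (K = 8.40 /M)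
    weak acid + scavenger → scavenged by-product (k = 242 /M/h)
    starting material + protic impurity → quenched substrate (k = 9.88 /M/h)

The nearest earlier time at which that conversion has moved by 5 points is 2.83 h. The neighbour flask read at 2.5 h holds 12.7% starting material. Carried to 4.0 h at the tail pace, that becomes 5.31%, and this flask holds 5.35%.

The readings are calculated with constants of no real substance; scatter was added.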